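Cuts, in retrosynthetic order: the five O–benzyl bonds; C4–C3 and O1–C2 of the flavan pyran ring; the C4a–C4 bond (hydroxymethyl carbon); the biaryl bond from flavone C3 to flavan C6.
Enabling feature: O1, C8a, C4a and C4 of the pyran ring are the four atoms of an ortho-quinone methide. C3 and C2 are the alkene of 4-vinylphenol, a vinylogous enol whose hydroxyl a chiral acid can hold; C2 is the only stereocentre and carries the 4-hydroxyphenyl group.
Forward: both flavone rings are bought as apigenin. Flavan ring A comes from phloroglucinol, marked at one oxygen with a silyl group and iodinated between the other two; a Negishi coupling joins the halves.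
Desilylation bares the one hydroxyl para to the flavone. Its two ortho positions are equivalent, so formylation and reduction give a single ortho-hydroxybenzyl alcohol, and only the 6-linked flavan can follow.
The pyran ring is the only ring built. It closes in the cycloaddition, where a BINOL-derived phosphoric acid sets C2 as S, and neutral hydrogenolysis ends the route without touching C2.

Key step: step 10

Assumption 1: the target carries no descriptor for the flavone C3–flavan C6 axis, so slowly interconverting rotamers about this bond are counted as one compound and only C2 is controlled.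
Assumption 2: the (R)-configured phosphoric acid is taken to deliver 2S; the sense of induction has to be checked on the first run, and the (S)-acid is used in the same way if it proves opposite.

Step 1
Reactants: 1 apigenin
Product: 2 tri-O-benzylapigenin [5,7-bis(benzyloxy)-2-(4-benzyloxyphenyl)-4H-chromen-4-one]
Conditions: BnBr (4.5 equiv), K2CO3, DMF, 80 °C
Reagents that add atoms: benzyl bromide, BrCc1ccccc1
Why: Williamson ether synthesis in which the 7- and 4'-phenoxides alkylate readily and excess benzyl bromide with heat also takes the chelated 5-hydroxyl, so that every flavone oxygen carries a group that falls under neutral hydrogenolysis.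

Step 2
Reactants: 3 phloroglucinol (anhydrous)
Product: 4 phloroglucinol mono(triisopropylsilyl) ether [5-(triisopropylsilyloxy)benzene-1,3-diol]
Conditions: iPr3SiCl (1 equiv), 3 (3 equiv), imidazole, DMF, 0 °C to rt
Reagents that add atoms: chlorotriisopropylsilane, CC(C)[Si](Cl)(C(C)C)C(C)C
Why: Statistical monosilylation of a threefold symmetric triol with the silyl chloride as limiting reagent, in which surplus phloroglucinol is washed out with water and the silyl ether singles out the oxygen that will become flavan O1.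

Step 3
Reactants: 4 phloroglucinol mono(triisopropylsilyl) ether
Product: 5 iodoresorcinol [2-iodo-5-(triisopropylsilyloxy)benzene-1,3-diol]
Conditions: I2 (1.0 equiv), NaHCO3, THF–H2O, 0 °C
Reagents that add atoms: iodine, II
Why: Electrophilic aromatic iodination under the aqueous NaHCO3 conditions that place iodine between the two hydroxyls of resorcinol and its 5-substituted congeners, with the two alternative positions further shielded here by the neighbouring triisopropylsilyl ether.

Step 4
Reactants: 5 iodoresorcinol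
Product: 6 aryl iodide [3,5-bis(benzyloxy)-4-iodophenoxy]triisopropylsilane
Conditions: BnBr (2.4 equiv), K2CO3, acetone, reflux
Reagents that add atoms: benzyl bromide, BrCc1ccccc1
Why: Williamson ether synthesis on a 2-iodoresorcinol, a routine transformation, under carbonate in acetone that leaves the hindered aryl silyl ether and the C–I bond alone.

Step 5
Reactants: 2 tri-O-benzylapigenin; 6 aryl iodide
Product: 9 coupled silyl ether [5,7-bis(benzyloxy)-2-(4-benzyloxyphenyl)-3-(2,6-bis(benzyloxy)-4-(triisopropylsilyloxy)phenyl)-4H-chromen-4-one], via 3-lithioflavone 7 (not isolated), via 3-(chlorozincio)flavone 8 (not isolated)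
Conditions: 2 (1.3 equiv), LiN(iPr)2, THF, −78 °C; ZnCl2, −78 °C to rt; 6, Pd2(dba)3 (2.5 mol%), RuPhos (10 mol%), THF, 65 °C
Reagents that add atoms: none
Why: C3 lithiation of a flavone with a lithium amide, transmetalation to zinc to stop ring opening of the vinyllithium, and Negishi coupling, whose tolerance of four ortho substituents with dialkylbiarylphosphine ligands fits this crowded C3–aryl bond.

Step 6
Reactants: 9 coupled silyl ether
Product: 10 phenol [5,7-bis(benzyloxy)-2-(4-benzyloxyphenyl)-3-(2,6-bis(benzyloxy)-4-hydroxyphenyl)-4H-chromen-4-one]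
Conditions: Bu4NF, AcOH, THF, 0 °C
Reagents that add atoms: none
Why: Fluoride-induced cleavage of an aryl silyl ether, buffered with acetic acid so that neither the pyranone nor the benzyl ethers see a basic medium.

Step 7
Reactants: 10 phenol
Product: 11 salicylaldehyde [2,4-bis(benzyloxy)-3-(5,7-bis(benzyloxy)-2-(4-benzyloxyphenyl)-4-oxo-4H-chromen-3-yl)-6-hydroxybenzaldehyde]
Conditions: MgCl2, Et3N, (CH2O)n, THF, reflux; cold 1 M HCl
Reagents that add atoms: paraformaldehyde (reacts as formaldehyde), C=O
Why: Casnati–Skattebøl ortho-formylation, in which the magnesium phenoxide delivers formaldehyde only ortho to the free hydroxyl, the two such positions are equivalent, and a second formaldehyde oxidises the benzylic alkoxide to the aldehyde.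

Step 8
Reactants: 11 salicylaldehyde
Product: 12 ortho-hydroxybenzyl alcohol [5,7-bis(benzyloxy)-2-(4-benzyloxyphenyl)-3-(2,6-bis(benzyloxy)-4-hydroxy-3-(hydroxymethyl)phenyl)-4H-chromen-4-one]
Conditions: NaBH4, THF–MeOH, 0 °C; pH 7 phosphate buffer; used without storage
Reagents that add atoms: none
Why: Borohydride 1,2-reduction of an aldehyde, much faster at 0 °C than any attack on the hindered vinylogous ester carbonyl of the flavone, with a neutral work-up because the electron-rich benzylic alcohol ionises easily.

Step 9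
Reactants: 13 4-acetoxystyrene
Product: 14 4-vinylphenol
Conditions: K2CO3 (10 mol%), MeOH, 0 °C to rt; used at once
Reagents that add atoms: none
Why: Base-catalysed transesterification of an aryl acetate, which frees the polymerisation-prone phenol from its stable commercial ester just before use.

Step 10
Reactants: 12 ortho-hydroxybenzyl alcohol; 14 4-vinylphenol
Product: 17 pentabenzyl ether [5,7-bis(benzyloxy)-2-(4-benzyloxyphenyl)-3-((2S)-5,7-bis(benzyloxy)-2-(4-hydroxyphenyl)-3,4-dihydro-2H-chromen-6-yl)-4H-chromen-4-one], via ortho-quinone methide 15 (not isolated), via para-quinone methide 16 (not isolated)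
Conditions: (R)-3,3'-bis(2,4,6-triisopropylphenyl)-1,1'-binaphthalene-2,2'-diyl hydrogen phosphate (10 mol%), 14 (3 equiv), 4 Å molecular sieves, CH2Cl2–toluene, −30 °C, slow addition of 12; Et3N before warming
Reagents that add atoms: none
Why: The acid protonates the benzylic hydroxyl of 12, whose ring carries three oxygen donors, and loss of water gives 15 bound to the phosphate at its carbonyl oxygen; the same phosphate holds the hydroxyl of 14, whose terminal alkene carbon adds as a vinylogous enol to the exocyclic methylene (C4–C3) to give 16, and the ring phenol of 16 then adds to the benzylic terminus (O1–C2). The closest known reaction type is the chiral Brønsted acid-catalysed [4+2] annulation of ortho-hydroxybenzyl alcohols with styrenes and hydroxystyrenes to chromans, backed by phosphoric acid-catalysed enantioselective 1,6-additions to para-quinone methides, and the terminally unsubstituted quinone methide and the para-placed hydroxyl are substrate variations within it. The pyran ring closes in a formal hetero-[4+2] sense, four atoms (O1, C8a, C4a, C4) from 15 and two (C3, C2) from 14, and the last event is a 6-exo-trig oxa-1,6-addition because the breaking C2=C1' bond lies outside the new ring. C2 is the only new stereocentre and is set in that closure by the catalyst alone, whose 3,3'-aryl walls leave one face of the hydrogen-bonded para-quinone methide open to the tethered phenol. The step needs the 6-linked and not the 8-linked flavan, which is secured because the oxygen para to the flavone is the only free hydroxyl next to the hydroxymethyl group while both oxygens flanking the flavone are benzylated, and the aryl group ends on C2 because the nucleophilic CH2 terminus pairs with the electrophilic methylene. Slow addition of 12 to excess 14 in the cold over sieves holds back self-alkylation of 15, cationic oligomerisation of 14 and acid reopening of 17.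

Step 11
Reactants: 17 pentabenzyl ether
Product: 18 target [5,7-dihydroxy-3-((2S)-5,7-dihydroxy-2-(4-hydroxyphenyl)-3,4-dihydro-2H-chromen-6-yl)-2-(4-hydroxyphenyl)-4H-chromen-4-one]
Conditions: H2 (1 atm), Pd(OH)2/C, THF–MeOH, rt, stopped after uptake of five equivalents
Reagents that add atoms: none
Why: Catalytic hydrogenolysis of aryl benzyl ethers as practised on benzylated catechins and flavans, in which the cyclic C2–O1 ether and the tetrasubstituted flavone alkene react more slowly and no acid or base is present that could open the 4'-hydroxyflavan and scramble C2.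

Compound list
1 | apigenin | O=c1cc(-c2ccc(O)cc2)oc2cc(O)cc(O)c12 | starting material
2 | tri-O-benzylapigenin | O=c1cc(-c2ccc(OCc3ccccc3)cc2)oc2cc(OCc3ccccc3)cc(OCc3ccccc3)c12 | intermediate
3 | phloroglucinol | Oc1cc(O)cc(O)c1 | starting material
4 | 5-(triisopropylsilyloxy)benzene-1,3-diol | CC(C)[Si](Oc1cc(O)cc(O)c1)(C(C)C)C(C)C | intermediate
5 | 2-iodo-5-(triisopropylsilyloxy)benzene-1,3-diol | CC(C)[Si](Oc1cc(O)c(I)c(O)c1)(C(C)C)C(C)C | intermediate
6 | [3,5-bis(benzyloxy)-4-iodophenoxy]triisopropylsilane | CC(C)[Si](Oc1cc(OCc2ccccc2)c(I)c(OCc2ccccc2)c1)(C(C)C)C(C)C | intermediate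
7 | 3-lithio derivative of tri-O-benzylapigenin | [Li]c1c(-c2ccc(OCc3ccccc3)cc2)oc2cc(OCc3ccccc3)cc(OCc3ccccc3)c2c1=O | intermediate
8 | 3-(chlorozincio) derivative of tri-O-benzylapigenin | Cl[Zn]c1c(-c2ccc(OCc3ccccc3)cc2)oc2cc(OCc3ccccc3)cc(OCc3ccccc3)c2c1=O | intermediate
9 | 5,7-bis(benzyloxy)-2-(4-benzyloxyphenyl)-3-(2,6-bis(benzyloxy)-4-(triisopropylsilyloxy)phenyl)-4H-chromen-4-one | O=c1c(-c2c(OCc3ccccc3)cc(O[Si](C(C)C)(C(C)C)C(C)C)cc2OCc2ccccc2)c(-c2ccc(OCc3ccccc3)cc2)oc2cc(OCc3ccccc3)cc(OCc3ccccc3)c12 | intermediate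
10 | 5,7-bis(benzyloxy)-2-(4-benzyloxyphenyl)-3-(2,6-bis(benzyloxy)-4-hydroxyphenyl)-4H-chromen-4-one | O=c1c(-c2c(OCc3ccccc3)cc(O)cc2OCc2ccccc2)c(-c2ccc(OCc3ccccc3)cc2)oc2cc(OCc3ccccc3)cc(OCc3ccccc3)c12 | intermediate
11 | 2,4-bis(benzyloxy)-3-(5,7-bis(benzyloxy)-2-(4-benzyloxyphenyl)-4-oxo-4H-chromen-3-yl)-6-hydroxybenzaldehyde | O=c1c(-c2c(OCc3ccccc3)cc(O)c(C=O)c2OCc2ccccc2)c(-c2ccc(OCc3ccccc3)cc2)oc2cc(OCc3ccccc3)cc(OCc3ccccc3)c12 | intermediate
12 | 5,7-bis(benzyloxy)-2-(4-benzyloxyphenyl)-3-(2,6-bis(benzyloxy)-4-hydroxy-3-(hydroxymethyl)phenyl)-4H-chromen-4-one | O=c1c(-c2c(OCc3ccccc3)cc(O)c(CO)c2OCc2ccccc2)c(-c2ccc(OCc3ccccc3)cc2)oc2cc(OCc3ccccc3)cc(OCc3ccccc3)c12 | intermediate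
13 | 4-acetoxystyrene | C=Cc1ccc(OC(C)=O)cc1 | starting material
14 | 4-vinylphenol | C=Cc1ccc(O)cc1 | intermediate
15 | ortho-quinone methide: 3-(2,6-bis(benzyloxy)-3-methylidene-4-oxocyclohexa-1,5-dien-1-yl)-5,7-bis(benzyloxy)-2-(4-benzyloxyphenyl)-4H-chromen-4-one | O=c1c(C2=C(OCc3ccccc3)C(=C)C(=O)C=C2OCc2ccccc2)c(-c2ccc(OCc3ccccc3)cc2)oc2cc(OCc3ccccc3)cc(OCc3ccccc3)c12 | intermediate
16 | para-quinone methide: 3-(2,6-bis(benzyloxy)-4-hydroxy-3-(3-(4-oxocyclohexa-2,5-dien-1-ylidene)propyl)phenyl)-5,7-bis(benzyloxy)-2-(4-benzyloxyphenyl)-4H-chromen-4-one | O=c1c(-c2c(OCc3ccccc3)cc(O)c(CCC=C3C=CC(=O)C=C3)c2OCc2ccccc2)c(-c2ccc(OCc3ccccc3)cc2)oc2cc(OCc3ccccc3)cc(OCc3ccccc3)c12 | intermediate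
17 | 5,7-bis(benzyloxy)-2-(4-benzyloxyphenyl)-3-((2S)-5,7-bis(benzyloxy)-2-(4-hydroxyphenyl)-3,4-dihydro-2H-chromen-6-yl)-4H-chromen-4-one | O=c1c(-c2c(OCc3ccccc3)cc3c(c2OCc2ccccc2)CC[C@@H](c2ccc(O)cc2)O3)c(-c2ccc(OCc3ccccc3)cc2)oc2cc(OCc3ccccc3)cc(OCc3ccccc3)c12 | intermediate
18 | 5,7-dihydroxy-3-((2S)-5,7-dihydroxy-2-(4-hydroxyphenyl)-3,4-dihydro-2H-chromen-6-yl)-2-(4-hydroxyphenyl)-4H-chromen-4-one | O=c1c(-c2c(O)cc3c(c2O)CC[C@@H](c2ccc(O)cc2)O3)c(-c2ccc(O)cc2)oc2cc(O)cc(O)c12 | target

Total step count: 11. Longest linear sequence: 9 steps (steps 2, 3, 4, 5, 6, 7, 8, 10 and 11, from phloroglucinol).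

Steps most likely to fail

Step 10.
- Facial discrimination in the O1–C2 closure may be poor. The catalyst has to control a centre that no substrate element biases, and the substrate enters as two rotamers about the biaryl axis that may respond differently.
- The basic pyranone carbonyl competes for the acid.
- The vinylphenol may oligomerise.
- Acid may reopen the pyran ring at C2–O1 and erode the enantiomeric purity.
- The fallback sets out from 11 and returns at 18, setting C2 by ketone reduction and invertive ring closure.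
- Wittig olefination of 11 with 1-(4-benzyloxyphenyl)-2-(triphenylphosphoranylidene)ethanone (toluene, 110 °C) should give the (E)-enone F1.
- Saturation of its alkene with H2 and RhCl(PPh3)3, which spares benzyl ethers, should give the saturated ketone F2.
- Noyori transfer hydrogenation with RuCl(p-cymene)[(R,R)-TsNCH(Ph)CH(Ph)NH2] in HCO2H–Et3N should give the (R)-benzylic alcohol F3.
- Intramolecular Mitsunobu etherification (PPh3, diisopropyl azodicarboxylate, THF, 0 °C) should close the pyran ring with inversion to the (2S)-flavan hexabenzyl ether F4, which the conditions of step 11 convert into 18.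

Step 5.
- The metalated flavone may open by β-elimination of the ring oxygen before it reaches zinc.
- Oxidative addition and reductive elimination at a bond with four ortho substituents may be too slow, so that the zinc reagent is simply protonated on work-up.
- The fallback sets out from 2 and 6 and returns at 9 with the roles of the partners exchanged, so the flavone becomes a stable electrophile.
- Lithiation of 2 as before (7) and quenching with I2 at −78 °C should give the 3-iodoflavone F5.
- Iodine–lithium exchange on 6 (n-BuLi, THF, −78 °C) should give the aryllithium F6, which with B(OMe)3 and dilute HCl should give the arylboronic acid F7.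
- Suzuki–Miyaura coupling of F5 with F7 (Pd(OAc)2, SPhos, K3PO4, toluene–H2O, 90 °C) should give 9.

Step 8.
- The borate of the product may lose its benzylic oxygen prematurely and be reduced further to the methyl compound.
- The free alcohol may self-condense during work-up or on silica.
- The fallback sets out from 10 and returns at 12 without an aldehyde or a hydride.
- Ortho-specific hydroxymethylation of 10 with PhB(OH)2 and (CH2O)n (catalytic propionic acid, toluene, reflux with removal of water) should give the storable 2-phenyl-4H-1,3,2-benzodioxaborinine F8.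
- Oxidative cleavage of its boron ester with H2O2 in THF at 0 °C, just before the key step, should release 12.

Further compounds
F1 | step 10 | 3-(2,6-bis(benzyloxy)-3-((1E)-3-(4-benzyloxyphenyl)-3-oxoprop-1-en-1-yl)-4-hydroxyphenyl)-5,7-bis(benzyloxy)-2-(4-benzyloxyphenyl)-4H-chromen-4-one | O=c1c(-c2c(OCc3ccccc3)cc(O)c(/C=C/C(=O)c3ccc(OCc4ccccc4)cc3)c2OCc2ccccc2)c(-c2ccc(OCc3ccccc3)cc2)oc2cc(OCc3ccccc3)cc(OCc3ccccc3)c12
F2 | step 10 | 3-(2,6-bis(benzyloxy)-3-(3-(4-benzyloxyphenyl)-3-oxopropyl)-4-hydroxyphenyl)-5,7-bis(benzyloxy)-2-(4-benzyloxyphenyl)-4H-chromen-4-one | O=c1c(-c2c(OCc3ccccc3)cc(O)c(CCC(=O)c3ccc(OCc4ccccc4)cc3)c2OCc2ccccc2)c(-c2ccc(OCc3ccccc3)cc2)oc2cc(OCc3ccccc3)cc(OCc3ccccc3)c12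
F3 | step 10 | 3-(2,6-bis(benzyloxy)-3-((3R)-3-(4-benzyloxyphenyl)-3-hydroxypropyl)-4-hydroxyphenyl)-5,7-bis(benzyloxy)-2-(4-benzyloxyphenyl)-4H-chromen-4-one | O=c1c(-c2c(OCc3ccccc3)cc(O)c(CC[C@@H](O)c3ccc(OCc4ccccc4)cc3)c2OCc2ccccc2)c(-c2ccc(OCc3ccccc3)cc2)oc2cc(OCc3ccccc3)cc(OCc3ccccc3)c12
F4 | step 10 | 5,7-bis(benzyloxy)-2-(4-benzyloxyphenyl)-3-((2S)-5,7-bis(benzyloxy)-2-(4-benzyloxyphenyl)-3,4-dihydro-2H-chromen-6-yl)-4H-chromen-4-one | O=c1c(-c2c(OCc3ccccc3)cc3c(c2OCc2ccccc2)CC[C@@H](c2ccc(OCc4ccccc4)cc2)O3)c(-c2ccc(OCc3ccccc3)cc2)oc2cc(OCc3ccccc3)cc(OCc3ccccc3)c12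
F5 | step 5 | 5,7-bis(benzyloxy)-2-(4-benzyloxyphenyl)-3-iodo-4H-chromen-4-one | O=c1c(I)c(-c2ccc(OCc3ccccc3)cc2)oc2cc(OCc3ccccc3)cc(OCc3ccccc3)c12
F6 | step 5 | [2,6-bis(benzyloxy)-4-(triisopropylsilyloxy)phenyl]lithium | [Li]c1c(OCc2ccccc2)cc(O[Si](C(C)C)(C(C)C)C(C)C)cc1OCc1ccccc1
F7 | step 5 | [2,6-bis(benzyloxy)-4-(triisopropylsilyloxy)phenyl]boronic acid | OB(O)c1c(OCc2ccccc2)cc(O[Si](C(C)C)(C(C)C)C(C)C)cc1OCc1ccccc1
F8 | step 8 | 3-(5,7-bis(benzyloxy)-2-phenyl-4H-1,3,2-benzodioxaborinin-6-yl)-5,7-bis(benzyloxy)-2-(4-benzyloxyphenyl)-4H-chromen-4-one | O=c1c(-c2c(OCc3ccccc3)cc3OB(c4ccccc4)OCc3c2OCc2ccccc2)c(-c2ccc(OCc3ccccc3)cc2)oc2cc(OCc3ccccc3)cc(OCc3ccccc3)c12
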